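A direct plan would oxygenate ring A stepwise: 2,3,4-trimethoxybenzaldehyde A1 would go by two Dakin/Baeyer–Villiger oxidations, a methylation and a formylation to 2,3,4,5-tetramethoxyphenol A2, then by acetylation with Fries shift to the o-hydroxyacetophenone A3.
Aldol condensation of A3 with 4-(benzyloxy)benzaldehyde A4 would give chalcone A5, iodine/DMSO closure of ring C at oxygen would give the benzyl-protected flavone A6, and hydrogenolysis would give the target.
Its weakest parts would be:
- the peracid oxygenation chain: four steps for two oxygens, no gain in complexity, and a quinone-prone arene under peroxide;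
- the Lewis-acid Fries acylation of the pentaoxygenated ring: the methoxy group next to the new carbonyl can be lost;
- the hot iodine-mediated ring closure on late chalcone: HI can cleave the 5-methoxy and benzyl ethers, and aurone or iodination side paths are open.

Plan of the new route: the four oxygen-bearing carbons C5–C8 of ring A are the C4O4 unit of dimethyl squarate, and the fusion bond C4a=C8a is the C5=C6 enol-ether edge of a 2-aryl-4-pyranone (ring C with ring B attached).
The retrosynthesis cuts C4a–C5 (electrocyclic key step) and C8–C8a (carbonyl addition), then the pyranone at C2–C3 and O1–C8a.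
Ring order: B is bought, C is made first (step 1), A is made last (step 3).
Ring A is oxygenated symmetrically (O at C5/C8, OMe at C6/C7), so either orientation of the annulation converges.
No peracid chain, no Fries step and no oxidative closure at oxygen arise: all ring-A oxygens come in one reagent and ring A closes at carbon.

Key step: step 3

Remark: lithiation of the 2-aryl-4-pyranone is assumed at C6, next to the ring oxygen; lithiation at C5 would lead through the regioisomeric adduct to the same hydroquinone. The three starting materials are taken as catalogue compounds.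

Step 1
Reactants: 1 4-(allyloxy)benzoic acid; 2 (E)-4-methoxybut-3-en-2-one
Product: 6 2-[4-(allyloxy)phenyl]-4H-pyran-4-one, via 4-(allyloxy)benzoyl chloride 3 (not isolated), via lithium 4-methoxybuta-1,3-dien-2-olate 4 (not isolated), via 1-aryl-5-methoxypent-4-ene-1,3-dione 5 (not isolated)
Conditions: (COCl)2 (1.2 equiv), DMF (cat.), CH2Cl2, 0 °C to rt, evaporate; 2 (2.1 equiv), LiN(SiMe3)2 (2.1 equiv), THF, −78 °C, 30 min, then 3 (1.0 equiv), −78 °C, 1 h; 1 M HCl; crude 5, CF3CO2H (0.2 equiv), toluene, rt, 6 h
Reagents that add atoms: none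
Why: Crossed Claisen-type C-acylation of the kinetic lithium dienolate (the second equivalent takes up the acidic diketone proton), followed by acid-catalysed 6-endo oxa-Michael addition of the enol oxygen and loss of methanol, should close the 4-pyranone; the allyl ether is inert to both stages and no stereocentre is formed.

Step 2
Reactants: 6 2-[4-(allyloxy)phenyl]-4H-pyran-4-one; 7 dimethyl squarate (3,4-dimethoxycyclobut-3-ene-1,2-dione)
Product: 10 4-hydroxy-2,3-dimethoxy-4-{4-oxo-6-[4-(allyloxy)phenyl]-4H-pyran-2-yl}cyclobut-2-en-1-one (racemic), via 6-lithio-4-pyranone 8 (not isolated), via lithium cyclobutenolate 9 (not isolated)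
Conditions: 2,2,6,6-tetramethylpiperidine (1.1 equiv), n-BuLi (1.05 equiv), THF, −78 °C; 6 added dropwise, −78 °C, 15 min; cannulated into 7 (1.3 equiv), THF, −78 °C, 30 min; sat. aq NH4Cl at −78 °C
Reagents that add atoms: none
Why: Deprotonative lithiation of the pyranone next to the ring oxygen by the hindered amide (by analogy with the low-temperature lithium-amide metalation of chromones and flavones), then 1,2-addition of the vinyllithium to one squarate carbonyl (the standard entry to 4-hydroxycyclobutenones), should join C8 to C8a; inverse addition keeps unmetalated pyranone scarce, and the racemic carbinol centre is erased in step 3.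

Step 3
Reactants: 10 4-hydroxy-2,3-dimethoxy-4-{4-oxo-6-[4-(allyloxy)phenyl]-4H-pyran-2-yl}cyclobut-2-en-1-one
Product: 13 2-[4-(allyloxy)phenyl]-5,8-dihydroxy-6,7-dimethoxy-4H-chromen-4-one, via (Z)-dienylketene 11 (not isolated), via 4aH-chromene-4,5-dione 12 (not isolated)
Conditions: toluene (degassed, 0.02 M), 110 °C, Ar, 3 h; evaporate under Ar, crude used at once
Reagents that add atoms: none
Why: Heating should open the cyclobutenone by conrotatory 4π electrocyclic cleavage of the C(OH)–C(=O) bond, the hydroxyl donor turning outward (torquoselectivity), so that (Z)-dienylketene 11 forms with the pyranone C5=C6 bond cis to the ketene; disrotatory 6π electrocyclisation then joins the ketene carbon to pyranone C5 (the C4a–C5 bond of the flavone), and dienone 12, whose 4a-H lies between two carbonyl groups, tautomerises to the aromatic hydroquinone. The closest known reaction type is the thermal ring expansion of 4-alkenyl- and 4-heteroaryl-4-hydroxycyclobutenones from squarate esters to annulated hydroquinones (Moore/Liebeskind benzannulation). Ring A is the only ring closed, at a carbon–carbon bond in a thermally allowed six-electron electrocyclic mode, while rings B and C are carried in intact. No stereocentre has to be controlled, since the carbinol centre of 10 and C4a of 12 both end as sp2 carbons. The selectivities needed are the sense of ring opening, secured by the outward preference of the OH group, and the site of closure, secured by the substrate because C5–H is the only position next to the point of attachment. As C5 to C8 carry O, OMe, OMe, O in a symmetrical order, even the opposite mode of attachment would give the same product.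

Step 4
Reactants: 13 2-[4-(allyloxy)phenyl]-5,8-dihydroxy-6,7-dimethoxy-4H-chromen-4-one
Product: 15 2-[4-(allyloxy)phenyl]-5,6,7,8-tetramethoxy-4H-chromen-4-one, via 5-hydroxy-6,7,8-trimethoxy flavone 14 (not isolated)
Conditions: Me2SO4 (5 equiv), K2CO3 (6 equiv), acetone (degassed), reflux, N2, 24 h; aq NH3
Reagents that add atoms: dimethyl sulfate, COS(=O)(=O)OC
Why: Williamson O-methylation (SN2) should take the free 8-OH first and then, under these forcing conditions, the 5-OH that is hydrogen-bonded to C4=O; ring A has no C–H left for C-alkylation, the allyl ether keeps the 4'-oxygen out of the reaction, and exclusion of air prevents oxidation of the hydroquinone to the 5,8-quinone.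

Step 5
Reactants: 15 2-[4-(allyloxy)phenyl]-5,6,7,8-tetramethoxy-4H-chromen-4-one
Product: 16 4'-hydroxy-5,6,7,8-tetramethoxyflavone
Conditions: Pd(PPh3)4 (5 mol %), morpholine (10 equiv), THF, rt, 2 h; 1 M HCl wash
Reagents that add atoms: none
Why: In this Tsuji–Trost deallylation, zerovalent palladium should add oxidatively to the allyl aryl ether and morpholine should capture the allyl group, while the four methyl ethers and the pyranone are untouched at room temperature; the product is achiral, so no configuration has to be set.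

Compound list
1 | 4-(allyloxy)benzoic acid | C=CCOc1ccc(cc1)C(=O)O | starting material
2 | (E)-4-methoxybut-3-en-2-one | CO/C=C/C(C)=O | starting material
3 | 4-(allyloxy)benzoyl chloride | C=CCOc1ccc(cc1)C(Cl)=O | intermediate
4 | lithium (E)-4-methoxybuta-1,3-dien-2-olate | [Li]OC(=C)/C=C/OC | intermediate
5 | (E)-1-[4-(allyloxy)phenyl]-5-methoxypent-4-ene-1,3-dione | C=CCOc1ccc(cc1)C(=O)CC(=O)/C=C/OC | intermediate
6 | 2-[4-(allyloxy)phenyl]-4H-pyran-4-one | O=c1cc(-c2ccc(OCC=C)cc2)occ1 | intermediate
7 | dimethyl squarate (3,4-dimethoxycyclobut-3-ene-1,2-dione) | COC1=C(OC)C(=O)C1=O | starting material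
8 | {4-oxo-6-[4-(allyloxy)phenyl]-4H-pyran-2-yl}lithium | [Li]c1cc(=O)cc(-c2ccc(OCC=C)cc2)o1 | intermediate
9 | lithium 2,3-dimethoxy-4-oxo-1-{4-oxo-6-[4-(allyloxy)phenyl]-4H-pyran-2-yl}cyclobut-2-en-1-olate (racemic) | [Li]OC1(c2cc(=O)cc(-c3ccc(OCC=C)cc3)o2)C(OC)=C(OC)C1=O | intermediate
10 | 4-hydroxy-2,3-dimethoxy-4-{4-oxo-6-[4-(allyloxy)phenyl]-4H-pyran-2-yl}cyclobut-2-en-1-one (racemic) | COC1=C(OC)C(O)(c2cc(=O)cc(-c3ccc(OCC=C)cc3)o2)C1=O | intermediate
11 | (Z)-4-hydroxy-2,3-dimethoxy-4-{4-oxo-6-[4-(allyloxy)phenyl]-4H-pyran-2-yl}buta-1,3-dien-1-one (dienylketene) | O=C=C(OC)/C(OC)=C(/O)c1cc(=O)cc(-c2ccc(OCC=C)cc2)o1 | intermediate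
12 | 2-[4-(allyloxy)phenyl]-8-hydroxy-6,7-dimethoxy-4aH-chromene-4,5-dione (racemic) | O=C1C=C(c2ccc(OCC=C)cc2)OC2=C(O)C(OC)=C(OC)C(=O)C12 | intermediate
13 | 2-[4-(allyloxy)phenyl]-5,8-dihydroxy-6,7-dimethoxy-4H-chromen-4-one | COc1c(OC)c(O)c2c(=O)cc(-c3ccc(OCC=C)cc3)oc2c1O | intermediate
14 | 2-[4-(allyloxy)phenyl]-5-hydroxy-6,7,8-trimethoxy-4H-chromen-4-one | COc1c(OC)c(O)c2c(=O)cc(-c3ccc(OCC=C)cc3)oc2c1OC | intermediate
15 | 2-[4-(allyloxy)phenyl]-5,6,7,8-tetramethoxy-4H-chromen-4-one | COc1c(OC)c(OC)c2c(=O)cc(-c3ccc(OCC=C)cc3)oc2c1OC | intermediate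
16 | 4'-hydroxy-5,6,7,8-tetramethoxyflavone (achiral) | COc1c(OC)c(OC)c2c(=O)cc(-c3ccc(O)cc3)oc2c1OC | target

Total step count: 5. Longest linear sequence: 5 steps (1 to 6 to 10 to 13 to 15 to 16).

Steps most likely to fail

Step 2. The lithiated pyranone may add in conjugate fashion to pyranone that is not yet metalated, its ring may open, or the amide may remove the C3 proton instead. The fallback would set out from 6 and come back at 10, making the metalation covalent and site-fixed. Zincation at C6 with TMPZnCl·LiCl in the presence of MgCl2 (THF, rt) should give the pyranylzinc chloride F1, and iodolysis with I2 should give 2-[4-(allyloxy)phenyl]-6-iodo-4H-pyran-4-one F2. Iodine–magnesium exchange (i-PrMgCl·LiCl, THF, −78 °C) should then give the pyranylmagnesium chloride F3, which would add to 7 to give the chloromagnesium alkoxide F4 and, after aqueous NH4Cl, cyclobutenone 10.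

Step 3. The ring may open with the hydroxyl group turned inward, so that the ketene is captured by that hydroxyl (lactonisation to a furanone), or closure onto the acceptor-substituted C5 may be slow enough for the ketene to oligomerise. The fallback would set out from 10 and come back at 14. The carbinol would be capped as its methyl ether (MeI, Ag2O, MeCN, rt) to give the 4-methoxycyclobutenone F5. An alkoxy group likewise rotates outward but cannot lactonise, so thermolysis (p-xylene, 130 °C) should lead through the methoxy dienylketene F6 and the 8-methoxy dienone F7 directly to 14, which the conditions of step 4 would then methylate at the 5-OH alone.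

Step 4. Traces of oxygen may oxidise the hydroquinone anion to the quinone before alkylation, and alkylation of the hydrogen-bonded 5-OH may stay incomplete. The fallback would set out from 13 and come back at 15, making the oxidation deliberate. Ag2O in CH2Cl2 should give the stable, purifiable flavone-5,8-quinone F8. Reductive methylation (aq Na2S2O4, then Me2SO4, KOH, Bu4NBr, THF/H2O, N2) would then regenerate the hydroquinone under excess reductant and alkylate it as the more reactive dianion to give 15.

Further compounds
F1 | step 2 | chloro{4-oxo-6-[4-(allyloxy)phenyl]-4H-pyran-2-yl}zinc | Cl[Zn]c1cc(=O)cc(-c2ccc(OCC=C)cc2)o1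
F2 | step 2 | 2-[4-(allyloxy)phenyl]-6-iodo-4H-pyran-4-one | Ic1cc(=O)cc(-c2ccc(OCC=C)cc2)o1
F3 | step 2 | chloro{4-oxo-6-[4-(allyloxy)phenyl]-4H-pyran-2-yl}magnesium | Cl[Mg]c1cc(=O)cc(-c2ccc(OCC=C)cc2)o1
F4 | step 2 | chloromagnesium 2,3-dimethoxy-4-oxo-1-{4-oxo-6-[4-(allyloxy)phenyl]-4H-pyran-2-yl}cyclobut-2-en-1-olate (racemic) | Cl[Mg]OC1(c2cc(=O)cc(-c3ccc(OCC=C)cc3)o2)C(OC)=C(OC)C1=O
F5 | step 3 | 2,3,4-trimethoxy-4-{4-oxo-6-[4-(allyloxy)phenyl]-4H-pyran-2-yl}cyclobut-2-en-1-one (racemic) | COC1=C(OC)C(OC)(c2cc(=O)cc(-c3ccc(OCC=C)cc3)o2)C1=O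
F6 | step 3 | (Z)-2,3,4-trimethoxy-4-{4-oxo-6-[4-(allyloxy)phenyl]-4H-pyran-2-yl}buta-1,3-dien-1-one | O=C=C(OC)/C(OC)=C(/OC)c1cc(=O)cc(-c2ccc(OCC=C)cc2)o1
F7 | step 3 | 2-[4-(allyloxy)phenyl]-6,7,8-trimethoxy-4aH-chromene-4,5-dione (racemic) | O=C1C=C(c2ccc(OCC=C)cc2)OC2=C(OC)C(OC)=C(OC)C(=O)C12
F8 | step 4 | 2-[4-(allyloxy)phenyl]-6,7-dimethoxy-4H-chromene-4,5,8-trione | O=C1C(OC)=C(OC)C(=O)c2c1c(=O)cc(-c1ccc(OCC=C)cc1)o2
A1 | direct plan | 2,3,4-trimethoxybenzaldehyde | COc1ccc(C=O)c(OC)c1OC
A2 | direct plan | 2,3,4,5-tetramethoxyphenol | COc1cc(O)c(OC)c(OC)c1OC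
A3 | direct plan | 1-(2-hydroxy-3,4,5,6-tetramethoxyphenyl)ethanone | CC(=O)c1c(O)c(OC)c(OC)c(OC)c1OC
A4 | direct plan | 4-(benzyloxy)benzaldehyde | O=Cc1ccc(OCc2ccccc2)cc1
A5 | direct plan | (E)-4-benzyloxy-2'-hydroxy-3',4',5',6'-tetramethoxychalcone | COc1c(OC)c(OC)c(C(=O)/C=C/c2ccc(OCc3ccccc3)cc2)c(O)c1OC
A6 | direct plan | 4'-benzyloxy-5,6,7,8-tetramethoxyflavone | COc1c(OC)c(OC)c2c(=O)cc(-c3ccc(OCc4ccccc4)cc3)oc2c1OC
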